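## Retrosynthetic overview

1. **Structural feature:** in the 4-hydroxy-2-pyranone ring, C2'–C3'–C4' is a malonyl unit, and O1'–C6'–C5' (bearing Et and Me) is the enol of 3-pentanone. C3' lies one CH2 from C8 of ring A, next to O7, so the malonyl unit can be stored as a 3-carboxy-3,4-dihydrocoumarin ring fused across O7/C8.
2. **Key disconnection:** C4'–C5' forms by C-acylation of the 3-pentanone enol silane with the acyl chloride. O1'–C2' forms when the enol oxygen displaces O7 from the lactone carbonyl, so the pyranone closes as the lactone opens and the 7-OH appears unprotected.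
3. **Lactone acid:** C8–CH2 and CH2–C3' come from (2S)-pinocembrin, formaldehyde and Meldrum's acid. Free 5,7-dihydroxyflavanones accept electrophiles at C6 at least as readily as at C8, so C6 is first blocked with iodine and unblocked by hydrogenolysis before activation.
4. **Ring order:** rings A, B and C are bought, the dihydrocoumarin lactone ring forms in step 2, and the pyranone ring forms in step 6 at the expense of the lactone ring.
5. **Stereochemistry:** C2 (S) is the only stereocentre. It comes from the chiral pool and is protected by using no base stronger than acetate.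

Key step: step 6

Assumption: commercial (2S)-pinocembrin is taken as enantiomerically pure. Because it lacks a 4'-hydroxyl, it should racemise only by base-induced opening of ring C to the chalcone, so every step is run base-free or acetate-buffered.

## Route

Step 1
Reactants: 1 (2S)-pinocembrin
Product: 2 (2S)-6-iodopinocembrin
Conditions: NIS (1.0 equiv), DMF, 0 °C → rt, dark
Reagents that add atoms: N-iodosuccinimide, O=C1CCC(=O)N1I
Why: Electrophilic aromatic iodination under neutral conditions goes to C6, the ring-A carbon flanked by both free hydroxyls and the preferred site of attack in flavonoids that keep the 5-OH, so iodine blocks the position that would otherwise compete with C8, and the absence of base leaves C2 (S) untouched.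

Step 2
Reactants: 2 (2S)-6-iodopinocembrin, 3 formaldehyde (charged as paraformaldehyde), 4 Meldrum's acid
Product: 7 6-iodo lactone acid (O7/C8-fused 3,4-dihydrocoumarin-3-carboxylic acid; epimers at the lactone α-carbon), via methylene Meldrum's acid 5 (not isolated), via C8-linked Meldrum's acid adduct 6 (not isolated)
Conditions: (CH2O)n (1.2 equiv), 4 (1.2 equiv), ethylenediammonium diacetate (10 mol %), MeCN, 40 °C; then TFA (0.2 equiv), 60 °C
Reagents that add atoms: none
Why: Yonemitsu-type three-component condensation: Knoevenagel condensation of 3 and 4 gives the strong Michael acceptor 5, the only free nucleophilic ring-A carbon (C8) adds to it in a Friedel–Crafts-type Michael reaction to give 6, and the neighbouring 7-OH then acylates itself on the Meldrum's ring with loss of acetone, while the acetate/TFA buffer and the 60 °C ceiling guard against chalcone opening at C2 and against decarboxylation; the new lactone α-centre forms as an epimer mixture, which is harmless because it becomes sp2 in step 6.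

Step 3
Reactants: 7 6-iodo lactone acid
Product: 8 lactone acid (O7/C8-fused 3,4-dihydrocoumarin-3-carboxylic acid of pinocembrin; epimers at the lactone α-carbon)
Conditions: H2 (1 atm), 10 % Pd/C, NaOAc (1.1 equiv), THF–AcOH (10:1), rt
Reagents that add atoms: none
Why: Palladium-catalysed hydrogenolysis cleaves the weak aryl C–I bond at 1 atm and room temperature, conditions under which the chelated C4 ketone, the benzylic C2–O1 ether and the lactone persist as they do in routine O-debenzylations of flavanones, and acetate traps the HI without opening ring C.

Step 4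
Reactants: 8 lactone acid
Product: 9 lactone acyl chloride (3-chlorocarbonyl-3,4-dihydrocoumarin fused at O7/C8; epimers at the lactone α-carbon; used crude)
Conditions: (COCl)2 (1.3 equiv), DMF (2 mol %), CH2Cl2, 0 °C → rt; evaporate
Reagents that add atoms: oxalyl chloride, O=C(Cl)C(=O)Cl
Why: Vilsmeier-type activation with oxalyl chloride and catalytic DMF converts malonic half-esters into their acyl chlorides without base, and the only free hydroxyl (5-OH) is tied up in the hydrogen bond to C4=O and is not acylated under these conditions.

Step 5
Reactants: 10 3-pentanone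
Product: 11 (Z)-3-(trimethylsilyloxy)pent-2-ene
Conditions: TMSOTf (1.05 equiv), Et3N (1.2 equiv), Et2O, 0 °C; distil
Reagents that add atoms: trimethylsilyl triflate, C[Si](C)(C)OS(=O)(=O)C(F)(F)F
Why: Soft enolisation with TMSOTf and triethylamine silylates the symmetrical ketone on oxygen and gives mainly the Z enol silane, whose geometry is of no consequence because C5'=C6' ends up inside the pyranone ring.

Step 6
Reactants: 9 lactone acyl chloride, 11 (Z)-3-(trimethylsilyloxy)pent-2-ene
Product: 13 CNP0326321.1 (target), via β-diketone lactone 12 (not isolated)
Conditions: 11 (3 equiv), ZnCl2 (30 mol %), CH2Cl2, −20 °C → rt; then PhMe, 80 °C; aq. citric acid/THF work-up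
Reagents that add atoms: none
Why: The Zn(II)-activated chlorocarbonyl carbon of 9 (or the aryloxycarbonyl ketene arising from it by loss of HCl, which excess 11 scavenges) is attacked by the nucleophilic C2 of enol silane 11, which forms C4'–C5', releases TMSCl and gives the 1,3-diketone 12; on warming, the C6' enol oxygen of 12 adds to the lactone carbonyl C2', the tetrahedral intermediate expels the C7 phenoxide, and C3'–H enolises to the 4-hydroxy-2-pyranone. The closest known reaction types are the Lewis-acid C-acylation of ketone enol silanes to 1,3-diketones, the one-flask pyranone synthesis from enol silanes and malonyl dichlorides, and the condensation of activated aryl malonates with ketones, of which this is the mixed chloride/aryl ester case. The pyranone is the only ring closed, by a 6-exo-trig addition–elimination (O1'–C2'), and its closure opens the dihydrocoumarin ring. No stereocentre is created, since the lactone α-carbon of 9 and C5' of 12 both end as sp2 carbons, and C2 stays S because no base is present that could open ring C to the chalcone. The order of the two acylations is fixed by the large reactivity gap between acyl chloride and lactone, C- over O-acylation is secured by Lewis-acid rather than fluoride or base activation, and regiochemistry is no issue because 3-pentanone is symmetrical. The ring switch is driven by the C7 aryloxide being para to the C4 ketone (an active ester) and by the vinylogous-acid stabilisation of the pyranone, holding the mixture cold until 9 is consumed keeps the liberated 7-OH from being acylated, and the 5-OH stays locked in its hydrogen bond to C4=O.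

## Compound list

1 | (2S)-pinocembrin, (2S)-5,7-dihydroxy-2-phenylchroman-4-one | O=C1C[C@@H](c2ccccc2)Oc2cc(O)cc(O)c21 | starting material
2 | (2S)-5,7-dihydroxy-6-iodo-2-phenylchroman-4-one (6-iodopinocembrin) | O=C1C[C@@H](c2ccccc2)Oc2cc(O)c(I)c(O)c21 | intermediate
3 | formaldehyde (charged as paraformaldehyde) | C=O | starting material
4 | Meldrum's acid, 2,2-dimethyl-1,3-dioxane-4,6-dione | CC1(C)OC(=O)CC(=O)O1 | starting material
5 | 5-methylene Meldrum's acid (not isolated) | C=C1C(=O)OC(C)(C)OC1=O | intermediate
6 | 5-{[(2S)-5,7-dihydroxy-6-iodo-4-oxo-2-phenylchroman-8-yl]methyl}-2,2-dimethyl-1,3-dioxane-4,6-dione (not isolated) | CC1(C)OC(=O)C(Cc2c(O)c(I)c(O)c3c2O[C@H](c2ccccc2)CC3=O)C(=O)O1 | intermediate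
7 | (2S)-5-hydroxy-6-iodo-4,8-dioxo-2-phenyl-3,4,9,10-tetrahydro-2H,8H-pyrano[2,3-f]chromene-9-carboxylic acid (C9 epimers) | O=C(O)C1Cc2c(c(I)c(O)c3c2O[C@H](c2ccccc2)CC3=O)OC1=O | intermediate
8 | (2S)-5-hydroxy-4,8-dioxo-2-phenyl-3,4,9,10-tetrahydro-2H,8H-pyrano[2,3-f]chromene-9-carboxylic acid (C9 epimers) | O=C(O)C1Cc2c(cc(O)c3c2O[C@H](c2ccccc2)CC3=O)OC1=O | intermediate
9 | (2S)-5-hydroxy-4,8-dioxo-2-phenyl-3,4,9,10-tetrahydro-2H,8H-pyrano[2,3-f]chromene-9-carbonyl chloride (C9 epimers) | O=C(Cl)C1Cc2c(cc(O)c3c2O[C@H](c2ccccc2)CC3=O)OC1=O | intermediate
10 | 3-pentanone | CCC(=O)CC | starting material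
11 | (Z)-3-(trimethylsilyloxy)pent-2-ene | C/C=C(/CC)O[Si](C)(C)C | intermediate
12 | (2S)-5-hydroxy-9-(2-methyl-3-oxopentanoyl)-2-phenyl-2,3,9,10-tetrahydro-4H,8H-pyrano[2,3-f]chromene-4,8-dione (side-chain and C9 epimers; not isolated) | CCC(=O)C(C)C(=O)C1Cc2c(cc(O)c3c2O[C@H](c2ccccc2)CC3=O)OC1=O | intermediate
13 | CNP0326321.1, (2S)-8-[(6-ethyl-4-hydroxy-5-methyl-2-oxo-2H-pyran-3-yl)methyl]-5,7-dihydroxy-2-phenylchroman-4-one | CCc1oc(=O)c(Cc2c(O)cc(O)c3c2O[C@H](c2ccccc2)CC3=O)c(O)c1C | target

## Step count

- Total step count: 6.
- Longest linear sequence: 5 (steps 1, 2, 3, 4, 6).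

## Steps most likely to fail

**Step 6.** Several processes could compete:
- O-acylation of the enol silane.
- Oligomerisation of the ketene formed by loss of HCl.
- Capture of that ketene through the lactone carbonyl oxygen in a [4+2] sense.
- A ring switch too slow to outrun retro-Claisen cleavage.

The fallback sets out from 11 and 2 and returns at 13. It makes the pyranone first and the methylene bridge last. Enol silane 11 and malonyl dichloride (Et2O, −78 °C → rt) should give 6-ethyl-4-hydroxy-5-methyl-2H-pyran-2-one F1. F1, formaldehyde 3 and 6-iodopinocembrin 2 are then combined under ethylenediammonium diacetate catalysis. This is a Knoevenagel condensation followed by Friedel–Crafts-type Michael addition of C8, the coupling known for methylene-bridged acylphloroglucinol–pyranone dimers, and it should give the 6-iodo derivative of the target F2. Hydrogenolysis as in step 3 then leads to 13.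

**Step 2.** Several processes could compete:
- Consumption of 5 by a second molecule of 4.
- Bridging of two flavanones by formaldehyde.
- Transfer of iodine from C6 to the CH-acid.
- Decarboxylation during lactonisation.

The fallback sets out from 2 and returns at 6. It reverses the polarity of the C–C bond formation. A Mannich reaction of 2 with Eschenmoser's salt (MeCN, rt) should give the C8 Mannich base (2S)-8-[(dimethylamino)methyl]-5,7-dihydroxy-6-iodo-2-phenylchroman-4-one F3. Heating F3 with 4 in MeCN, where 4 buffers the amine as its salt, expels dimethylamine to give the ring-A o-quinone methide F4. Compound 4 captures F4 by Michael addition to give 6, which lactonises as in step 2.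

**Step 1.** Positional selectivity between C6 and C8 may be poor, or iodination may run on to the diiodide.

The fallback sets out from 1 and returns at 8. It uses no blocking group and replaces regiocontrol by separation at a neutral, easily chromatographed stage. Vilsmeier–Haack formylation of 1 (POCl3, DMF, MeCN, 0 °C → rt; aq. NaOAc), followed by chromatographic removal of the C6 isomer, should give 8-formylpinocembrin F5. Knoevenagel condensation of F5 with 4 and spontaneous lactonisation (ethylenediammonium diacetate, EtOH, rt) gives the fused coumarin-3-carboxylic acid F6. Conjugate reduction of its C9=C10 bond (H2, Pd/C, THF) gives 8.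

## Further compounds

F1 | step 6 | 6-ethyl-4-hydroxy-5-methyl-2H-pyran-2-one | CCc1oc(=O)cc(O)c1C
F2 | step 6 | (2S)-8-[(6-ethyl-4-hydroxy-5-methyl-2-oxo-2H-pyran-3-yl)methyl]-5,7-dihydroxy-6-iodo-2-phenylchroman-4-one | CCc1oc(=O)c(Cc2c(O)c(I)c(O)c3c2O[C@H](c2ccccc2)CC3=O)c(O)c1C
F3 | step 2 | (2S)-8-[(dimethylamino)methyl]-5,7-dihydroxy-6-iodo-2-phenylchroman-4-one | CN(C)Cc1c(O)c(I)c(O)c2c1O[C@H](c1ccccc1)CC2=O
F4 | step 2 | (2S)-5-hydroxy-6-iodo-8-methylidene-2-phenyl-2,3-dihydrochromene-4,7-dione (o-quinone methide) | C=C1C(=O)C(I)=C(O)C2=C1O[C@H](c1ccccc1)CC2=O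
F5 | step 1 | (2S)-5,7-dihydroxy-4-oxo-2-phenylchroman-8-carbaldehyde (8-formylpinocembrin) | O=Cc1c(O)cc(O)c2c1O[C@H](c1ccccc1)CC2=O
F6 | step 1 | (2S)-5-hydroxy-4,8-dioxo-2-phenyl-3,4-dihydro-2H,8H-pyrano[2,3-f]chromene-9-carboxylic acid | O=C(O)C1=Cc2c(cc(O)c3c2O[C@H](c2ccccc2)CC3=O)OC1=O
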